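**Retrosynthetic overview**
- The strategy rests on the C3(sp3)–C8'' aryl bond: it lies alpha to the C4 carbonyl in ring C of the upper (eriodictyol) unit and cis to the C2 catechol ring. It is traced back to a C4–C8'' bond by a semipinacol 1,2-aryl shift in the C3 mesylate of a 2,3-trans-3,4-cis-4-aryl-flavan-3,4-diol (19 to 20), which inverts C3.
- The diol comes from dihydroxylation of a 4-aryl-flav-3-ene (15) on the face opposite the C2 aryl. The flavene comes from 1,2-addition of the C8''-metalated lower flavan (9) to the C4 ketone of the upper flavanone (11), then dehydration.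
- Both halves come from one chromone (4) by catalytic asymmetric conjugate arylation with enantiomeric ligands; seven benzyl ethers are removed at the end.
- Ring order: the pyranone ring (ring C of each half) is made once, in chromone 4; no ring is closed after that.

Key step: step 15

Remark: which enantiomer of the bisphosphine gives which C2 configuration is assigned by analogy with arylation of simple cyclic enones. It is to be confirmed on the first batch (sign of rotation of debenzylated 6 against (S)-naringenin); if the sense is opposite, the ligands of steps 4 and 8 are exchanged. MeO-F12-BIPHEP is (6,6'-dimethoxybiphenyl-2,2'-diyl)bis[bis(3,4,5-trifluorophenyl)phosphine]. Locants with '' refer to the lower (naringenin) unit.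

**Route**

Step 1
Reactants: 1 2',4',6'-trihydroxyacetophenone
Product: 2 1-[2,4-bis(benzyloxy)-6-hydroxyphenyl]ethan-1-one
Conditions: BnBr (2.1 equiv), K2CO3, DMF, rt
Reagents that add atoms: benzyl bromide BrCc1ccccc1
Why: Williamson etherification; the hydroxyl hydrogen-bonded to the acetyl carbonyl is the least nucleophilic, so two equivalents of bromide should alkylate the other two phenols and leave the chelated one free for ring closure.

Step 2
Reactants: 2 1-[2,4-bis(benzyloxy)-6-hydroxyphenyl]ethan-1-one
Product: 3 (E)-1-[2,4-bis(benzyloxy)-6-hydroxyphenyl]-3-(dimethylamino)prop-2-en-1-one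
Conditions: DMF dimethyl acetal, toluene, 100 °C
Reagents that add atoms: N,N-dimethylformamide dimethyl acetal COC(OC)N(C)C
Why: Enaminone formation by condensation of the acetyl methyl group with the amide acetal, which supplies the future C2 carbon with loss of two methanol.

Step 3
Reactants: 3 (E)-enaminone
Product: 4 5,7-bis(benzyloxy)-4H-chromen-4-one
Conditions: conc. HCl (aq), CH2Cl2, 40 °C
Reagents that add atoms: none
Why: Acid-promoted addition–elimination cyclisation, in which the free phenol adds to the protonated enaminone and dimethylamine leaves to close the pyranone ring; benzyl aryl ethers tolerate these conditions.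

Step 4
Reactants: 4 5,7-bis(benzyloxy)-4H-chromen-4-one; 5 4-(benzyloxy)phenylboronic acid
Product: 6 (S)-5,7-bis(benzyloxy)-2-[4-(benzyloxy)phenyl]chroman-4-one (tri-O-benzylnaringenin)
Conditions: [RhOH(cod)]2 (cat.), (S)-MeO-F12-BIPHEP (cat.), toluene/H2O, 40 °C
Reagents that add atoms: none
Why: Hayashi–Miyaura rhodium-catalysed asymmetric 1,4-addition of an arylboronic acid to a chromone under base-free conditions that do not open the flavanone; the electron-poor chiral bisphosphine selects the enone face, so C2'' should form as S.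

Step 5
Reactants: 6 (S)-tri-O-benzylnaringenin
Product: 7 (2S,4S)-5,7-bis(benzyloxy)-2-[4-(benzyloxy)phenyl]chroman-4-ol (2,4-cis)
Conditions: NaBH4, THF/MeOH, 0 °C
Reagents that add atoms: none
Why: Borohydride reduction of the ketone; axial hydride delivery on the half-chair with an equatorial C2 aryl should give the equatorial, 2,4-cis alcohol (this centre is only a mask and is oxidised back in step 13).

Step 6
Reactants: 7 (2S,4S)-flavan-4-ol
Product: 8 (2S,4S)-5,7-bis(benzyloxy)-2-[4-(benzyloxy)phenyl]-4-(tert-butyldimethylsilyloxy)chroman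
Conditions: TBSOTf, 2,6-lutidine, CH2Cl2, −78 → 0 °C
Reagents that add atoms: tert-butyldimethylsilyl trifluoromethanesulfonate CC(C)(C)[Si](C)(C)OS(=O)(=O)C(F)(F)F
Why: O-silylation of a hindered secondary alcohol with the silyl triflate, kept basic by lutidine so that the easily ionised benzylic C4''–O bond is not exposed to acid.

Step 7
Reactants: 8 silyl ether
Product: 9 (2S,4S)-8-bromo-5,7-bis(benzyloxy)-2-[4-(benzyloxy)phenyl]-4-(tert-butyldimethylsilyloxy)chroman
Conditions: NBS (1.0 equiv), CH2Cl2, −78 → 0 °C, dark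
Reagents that add atoms: N-bromosuccinimide O=C1CCC(=O)N1Br
Why: Electrophilic aromatic bromination; in 5,7-dialkoxyflavans monobromination with N-bromosuccinimide goes to C8 (between the ring oxygen and one ether) in preference to the more crowded C6, and the trioxygenated ring A is far more reactive than the mono-oxygenated ring B.

Step 8
Reactants: 4 5,7-bis(benzyloxy)-4H-chromen-4-one; 10 3,4-bis(benzyloxy)phenylboronic acid
Product: 11 (R)-5,7-bis(benzyloxy)-2-[3,4-bis(benzyloxy)phenyl]chroman-4-one (tetra-O-benzyleriodictyol)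
Conditions: [RhOH(cod)]2 (cat.), (R)-MeO-F12-BIPHEP (cat.), toluene/H2O, 40 °C
Reagents that add atoms: none
Why: The same Hayashi–Miyaura asymmetric 1,4-addition as in step 4 with the mirror-image ligand, so the opposite enone face is arylated and C2 should form as R.

Step 9
Reactants: 9 8-bromoflavan silyl ether; 11 (R)-tetra-O-benzyleriodictyol
Product: 14 tertiary carbinol in which C4 of the upper chroman carries OH and the C8'' carbon of the lower flavan (upper C2 R; lower 2S,4S; both C4 epimers), via aryllithium 12 (not isolated), via arylcerium dichloride 13 (not isolated)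
Conditions: 9, n-BuLi, THF, −78 °C; anhydrous CeCl3, −78 °C; then 11, −78 → −40 °C; H2O
Reagents that add atoms: none
Why: Bromine–lithium exchange, transmetalation to the weakly basic organocerium and 1,2-addition to the ketone; cerium suppresses enolisation and the ring opening that would follow it in the flavanone, and the configuration of the new C4 carbinol does not matter because C4 becomes sp2 in step 10.

Step 10
Reactants: 14 tertiary carbinol
Product: 15 (R)-4-aryl-2H-chromene (flav-3-ene) with the lower silyloxyflavan attached through C8'' at C4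
Conditions: Burgess reagent, THF, rt → 50 °C, dark
Reagents that add atoms: none
Why: Burgess dehydration of a tertiary dibenzylic alcohol under neutral conditions (acid would ionise the C4'' silyl ether); C3 carries the only beta hydrogens, so only the C3=C4 alkene can form and C2 is untouched.

Step 11
Reactants: 15 4-aryl-flav-3-ene
Product: 16 2,3-trans-3,4-cis-4-aryl-flavan-3,4-diol (both hydroxyls on the face opposite the C2 aryl, the C8'' aryl on C4 cis to the C2 aryl; lower unit still the 4''-silyl ether)
Conditions: OsO4 (cat.), NMO, acetone/H2O, rt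
Reagents that add atoms: osmium tetroxide O=[Os](=O)(=O)=O; N-methylmorpholine N-oxide C[N+]1([O-])CCOCC1; water O
Why: Upjohn syn-dihydroxylation; the osmium reagent should approach the flavene on the face away from the C2 aryl, which sets C3–OH trans to that aryl and C4–OH cis to C3–OH in one suprafacial event.

Step 12
Reactants: 16 diol silyl ether
Product: 17 triol (free C4''–OH on the lower unit, C3–OH and C4–OH on the upper unit)
Conditions: TBAF, THF, 0 °C → rt
Reagents that add atoms: none
Why: Fluoride desilylation, carried out while the molecule holds no ketone and therefore no base-sensitive flavanone.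

Step 13
Reactants: 17 triol
Product: 18 diol with the lower flavanone ketone restored (C4''=O; upper 3,4-diol unchanged)
Conditions: DDQ (1.2 equiv), CH2Cl2/pH 7 phosphate buffer, 0 °C
Reagents that add atoms: none
Why: Benzylic oxidation by hydride abstraction with DDQ; only C4''–H is activated by a 2,4,6-trioxygenated ring, whereas the C3 carbinol is not benzylic and C4 has no hydrogen, and the buffer removes the acidic hydroquinone before it can ionise the C4 carbinol.

Step 14
Reactants: 18 diol ketone
Product: 19 C3 methanesulfonate of 18 (tertiary C4–OH free, cis to the mesylate)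
Conditions: MsCl, Et3N, CH2Cl2, −20 °C; cold NaHCO3 work-up, used crude
Reagents that add atoms: methanesulfonyl chloride CS(=O)(=O)Cl
Why: Sulfonylation through the sulfene takes the secondary C3 hydroxyl and leaves the tertiary one, and the cis hydroxyl cannot displace the mesylate to form an epoxide.

Step 15
Reactants: 19 C3 mesylate
Product: 20 hepta-O-benzyl ether of the target, (2R,3R,2''S), 2,3-cis
Conditions: Et3Al (3 equiv), CH2Cl2, −78 °C; pH 7 buffer/Rochelle salt quench at −78 °C
Reagents that add atoms: none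
Why: Et3Al turns the tertiary C4 hydroxyl into a diethylaluminium alkoxide (ethane is lost) whose aluminium also binds the cis C3 mesylate; as the C3–O bond ionises, the C8'' aryl lying antiperiplanar to it bridges C4 and C3 in a phenonium-like transition state and ends on C3, while the alkoxide oxygen closes down to the C4 carbonyl, so C4–C8'' is exchanged for C3–C8''. The closest known reaction type is the organoaluminium-promoted semipinacol rearrangement of 2-sulfonyloxy tertiary alcohols with 1,2-aryl migration, which is stereospecific with inversion at the migration terminus. No ring is closed or opened; ring C is kept and only the exocyclic aryl moves. The new stereocentre C3 is controlled by the C3–O configuration that step 11 placed anti to the C2 aryl: inversion puts the migrated aryl cis to the C2 aryl. Selectivity required is that the exocyclic C8'' aryl moves and not ring carbon C4a (ring contraction) or the C2 aryl, and that elimination does not compete; this should be secured because the alkoxide push acts only on groups attached to C4, allylic-type strain against the peri C5 benzyloxy group disfavours an equatorial aryl at C4 so that the reactive half-chair has this aryl pseudoaxial and anti to an axial C3–OMs, and the 2,4,6-trioxygenated ring has a high migratory aptitude. The product is an enolisable cis alpha-aryl ketone, so the mixture is quenched cold into neutral buffer to avoid epimerisation to the trans isomer.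

Step 16
Reactants: 20 hepta-O-benzyl ether
Product: 21 (2R,3R)-2-(3,4-dihydroxyphenyl)-5,7-dihydroxy-3-[(2S)-5,7-dihydroxy-2-(4-hydroxyphenyl)-4-oxochroman-8-yl]chroman-4-one (target)
Conditions: H2 (1 atm), Pd/C, EtOAc/MeOH, rt
Reagents that add atoms: none
Why: Hydrogenolysis of the seven benzyl aryl ethers over Pd/C under neutral conditions, which should spare the two conjugated aryl ketones and the base-labile 2,3-cis centre at C3.

**Compound list**
1 | 2',4',6'-trihydroxyacetophenone | CC(=O)c1c(O)cc(O)cc1O | starting material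
2 | 1-[2,4-bis(benzyloxy)-6-hydroxyphenyl]ethan-1-one | CC(=O)c1c(O)cc(OCc2ccccc2)cc1OCc1ccccc1 | intermediate
3 | (E)-1-[2,4-bis(benzyloxy)-6-hydroxyphenyl]-3-(dimethylamino)prop-2-en-1-one | CN(C)/C=C/C(=O)c1c(O)cc(OCc2ccccc2)cc1OCc1ccccc1 | intermediate
4 | 5,7-bis(benzyloxy)-4H-chromen-4-one | O=c1ccoc2cc(OCc3ccccc3)cc(OCc3ccccc3)c12 | intermediate
5 | 4-(benzyloxy)phenylboronic acid | OB(O)c1ccc(OCc2ccccc2)cc1 | starting material
6 | (S)-5,7-bis(benzyloxy)-2-[4-(benzyloxy)phenyl]chroman-4-one | O=C1C[C@@H](c2ccc(OCc3ccccc3)cc2)Oc2cc(OCc3ccccc3)cc(OCc3ccccc3)c12 | intermediate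
7 | (2S,4S)-5,7-bis(benzyloxy)-2-[4-(benzyloxy)phenyl]chroman-4-ol | O[C@H]1C[C@@H](c2ccc(OCc3ccccc3)cc2)Oc2cc(OCc3ccccc3)cc(OCc3ccccc3)c12 | intermediate
8 | (2S,4S)-5,7-bis(benzyloxy)-2-[4-(benzyloxy)phenyl]-4-(tert-butyldimethylsilyloxy)chroman | CC(C)(C)[Si](C)(C)O[C@H]1C[C@@H](c2ccc(OCc3ccccc3)cc2)Oc2cc(OCc3ccccc3)cc(OCc3ccccc3)c12 | intermediate
9 | (2S,4S)-8-bromo-5,7-bis(benzyloxy)-2-[4-(benzyloxy)phenyl]-4-(tert-butyldimethylsilyloxy)chroman | CC(C)(C)[Si](C)(C)O[C@H]1C[C@@H](c2ccc(OCc3ccccc3)cc2)Oc2c(Br)c(OCc3ccccc3)cc(OCc3ccccc3)c12 | intermediate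
10 | 3,4-bis(benzyloxy)phenylboronic acid | OB(O)c1ccc(OCc2ccccc2)c(OCc2ccccc2)c1 | starting material
11 | (R)-5,7-bis(benzyloxy)-2-[3,4-bis(benzyloxy)phenyl]chroman-4-one | O=C1C[C@H](c2ccc(OCc3ccccc3)c(OCc3ccccc3)c2)Oc2cc(OCc3ccccc3)cc(OCc3ccccc3)c12 | intermediate
12 | 8-lithio derivative of 9 (aryllithium) | CC(C)(C)[Si](C)(C)O[C@H]1C[C@@H](c2ccc(OCc3ccccc3)cc2)Oc2c([Li])c(OCc3ccccc3)cc(OCc3ccccc3)c12 | intermediate (not isolated)
13 | 8-(dichlorocerio) derivative of 9 (arylcerium dichloride) | CC(C)(C)[Si](C)(C)O[C@H]1C[C@@H](c2ccc(OCc3ccccc3)cc2)Oc2c([Ce](Cl)Cl)c(OCc3ccccc3)cc(OCc3ccccc3)c12 | intermediate (not isolated)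
14 | C4-aryl tertiary carbinol, halves joined C4 to C8'' (both C4 epimers) | CC(C)(C)[Si](C)(C)O[C@H]1C[C@@H](c2ccc(OCc3ccccc3)cc2)Oc2c(C3(O)C[C@H](c4ccc(OCc5ccccc5)c(OCc5ccccc5)c4)Oc4cc(OCc5ccccc5)cc(OCc5ccccc5)c43)c(OCc3ccccc3)cc(OCc3ccccc3)c12 | intermediate
15 | (R)-4-aryl-flav-3-ene | CC(C)(C)[Si](C)(C)O[C@H]1C[C@@H](c2ccc(OCc3ccccc3)cc2)Oc2c(C3=C[C@H](c4ccc(OCc5ccccc5)c(OCc5ccccc5)c4)Oc4cc(OCc5ccccc5)cc(OCc5ccccc5)c43)c(OCc3ccccc3)cc(OCc3ccccc3)c12 | intermediate
16 | 2,3-trans-3,4-cis-4-aryl-flavan-3,4-diol, 4''-silyl ether | CC(C)(C)[Si](C)(C)O[C@H]1C[C@@H](c2ccc(OCc3ccccc3)cc2)Oc2c([C@]3(O)[C@@H](O)[C@H](c4ccc(OCc5ccccc5)c(OCc5ccccc5)c4)Oc4cc(OCc5ccccc5)cc(OCc5ccccc5)c43)c(OCc3ccccc3)cc(OCc3ccccc3)c12 | intermediate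
17 | triol (4''-OH, 3-OH, 4-OH) | O[C@H]1C[C@@H](c2ccc(OCc3ccccc3)cc2)Oc2c([C@]3(O)[C@@H](O)[C@H](c4ccc(OCc5ccccc5)c(OCc5ccccc5)c4)Oc4cc(OCc5ccccc5)cc(OCc5ccccc5)c43)c(OCc3ccccc3)cc(OCc3ccccc3)c12 | intermediate
18 | 3,4-diol with lower flavanone ketone | O=C1C[C@@H](c2ccc(OCc3ccccc3)cc2)Oc2c([C@]3(O)[C@@H](O)[C@H](c4ccc(OCc5ccccc5)c(OCc5ccccc5)c4)Oc4cc(OCc5ccccc5)cc(OCc5ccccc5)c43)c(OCc3ccccc3)cc(OCc3ccccc3)c12 | intermediate
19 | C3 mesylate of 18 | O=C1C[C@@H](c2ccc(OCc3ccccc3)cc2)Oc2c([C@]3(O)[C@@H](OS(C)(=O)=O)[C@H](c4ccc(OCc5ccccc5)c(OCc5ccccc5)c4)Oc4cc(OCc5ccccc5)cc(OCc5ccccc5)c43)c(OCc3ccccc3)cc(OCc3ccccc3)c12 | intermediate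
20 | hepta-O-benzyl ether of the target, (2R,3R,2''S) | O=C1C[C@@H](c2ccc(OCc3ccccc3)cc2)Oc2c1c(OCc1ccccc1)cc(OCc1ccccc1)c2[C@H]1C(=O)c2c(OCc3ccccc3)cc(OCc3ccccc3)cc2O[C@H]1c1ccc(OCc2ccccc2)c(OCc2ccccc2)c1 | intermediate
21 | CNP0105436.1, (2R,3R)-2-(3,4-dihydroxyphenyl)-5,7-dihydroxy-3-[(2S)-5,7-dihydroxy-2-(4-hydroxyphenyl)-4-oxochroman-8-yl]chroman-4-one | O=C1C[C@@H](c2ccc(O)cc2)Oc2c1c(O)cc(O)c2[C@H]1C(=O)c2c(O)cc(O)cc2O[C@H]1c1ccc(O)c(O)c1 | target

**Step count**
Total: 16 steps. Longest linear sequence: 15 steps (steps 1–7, then 9–16).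

**Steps most likely to fail**

Step 15. The aryl shift may lose out to migration of ring carbon C4a from the diequatorial conformer (ring contraction) or to elimination, and the cis product may epimerise to trans during quench. The fallback sets out from 18 and returns at 20. Buffered Dess–Martin periodinane should oxidise the secondary C3 hydroxyl of 18 to the 4-aryl-4-hydroxyflavan-3-one F1. An alpha-ketol rearrangement (Al(OiPr)3, toluene, warm) should then move the C8'' aryl from C4 to C3, driven by conjugation of the new C4 carbonyl with ring A, and give the 3-aryl-3-hydroxyflavan-4-one F2. SmI2 in THF/MeOH at −78 °C should remove the tertiary alpha-hydroxyl; the samarium enolate is protonated kinetically on the face opposite the C2 aryl, which places the C3 aryl cis to it and gives 20.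

Step 9. The hindered aryl metal may act as a base toward the deactivated, peri-shielded ketone, so that enolisation and ring opening of 11 replace addition. The fallback sets out from 11 and 9 and returns at 15, using cross-coupling instead of carbonyl addition. Tf2O with 2,6-di-tert-butyl-4-methylpyridine should convert 11, without a free enolate, into the (R)-4-triflyloxy-2H-chromene F3. Aryllithium 12 is quenched with 2-isopropoxy-4,4,5,5-tetramethyl-1,3,2-dioxaborolane to give the C8'' pinacol boronate F4. Suzuki–Miyaura coupling of F3 with F4 (Pd(OAc)2, SPhos, K3PO4, toluene/H2O) should give flavene 15 directly.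

Step 13. The oxidation may lose chemoselectivity: hydride abstraction at other benzylic positions, or acid-triggered ionisation of the C4 carbinol next to the free diol. The fallback sets out from 15 and returns at 18 by restoring the ketone before the diol exists. TBAF should desilylate 15 to the flavene alcohol F5; buffered Dess–Martin periodinane should oxidise its only hydroxyl to the flavene ketone F6; OsO4/NMO dihydroxylation of F6 on the face opposite the C2 aryl should then give 18.

**Further compounds**
F1 | step 15 | 4-aryl-4-hydroxyflavan-3-one (C3 ketone of 18) | O=C1C[C@@H](c2ccc(OCc3ccccc3)cc2)Oc2c([C@]3(O)C(=O)[C@H](c4ccc(OCc5ccccc5)c(OCc5ccccc5)c4)Oc4cc(OCc5ccccc5)cc(OCc5ccccc5)c43)c(OCc3ccccc3)cc(OCc3ccccc3)c12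
F2 | step 15 | 3-aryl-3-hydroxyflavan-4-one (C3 configuration immaterial) | O=C1C[C@@H](c2ccc(OCc3ccccc3)cc2)Oc2c1c(OCc1ccccc1)cc(OCc1ccccc1)c2C1(O)C(=O)c2c(OCc3ccccc3)cc(OCc3ccccc3)cc2O[C@H]1c1ccc(OCc2ccccc2)c(OCc2ccccc2)c1
F3 | step 9 | (R)-5,7-bis(benzyloxy)-2-[3,4-bis(benzyloxy)phenyl]-2H-chromen-4-yl trifluoromethanesulfonate | O=S(=O)(OC1=C[C@H](c2ccc(OCc3ccccc3)c(OCc3ccccc3)c2)Oc2cc(OCc3ccccc3)cc(OCc3ccccc3)c12)C(F)(F)F
F4 | step 9 | C8'' pinacol boronate of the lower silyloxyflavan | CC(C)(C)[Si](C)(C)O[C@H]1C[C@@H](c2ccc(OCc3ccccc3)cc2)Oc2c(B3OC(C)(C)C(C)(C)O3)c(OCc3ccccc3)cc(OCc3ccccc3)c12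
F5 | step 13 | flavene alcohol (15 without the silyl group) | O[C@H]1C[C@@H](c2ccc(OCc3ccccc3)cc2)Oc2c(C3=C[C@H](c4ccc(OCc5ccccc5)c(OCc5ccccc5)c4)Oc4cc(OCc5ccccc5)cc(OCc5ccccc5)c43)c(OCc3ccccc3)cc(OCc3ccccc3)c12
F6 | step 13 | flavene ketone (4-aryl-flav-3-ene with lower flavanone) | O=C1C[C@@H](c2ccc(OCc3ccccc3)cc2)Oc2c(C3=C[C@H](c4ccc(OCc5ccccc5)c(OCc5ccccc5)c4)Oc4cc(OCc5ccccc5)cc(OCc5ccccc5)c43)c(OCc3ccccc3)cc(OCc3ccccc3)c12
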